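**Plan**

- Locants: ring fusion C1/C5; five-membered ring C1–C2–C3(OH)–C4(=CH2)–C5; seven-membered ring C5–C6(OH)–C7–C8–C9(OH)–C10(=CH2)–C1; side chain on C7 is C11(Me)–C12(OAc)–C13–C14=C15.
- Enabling feature: O6 and O12 stand 1,4 across C7–C11 and the C7/C11/C12 triad is all-cis. C6–C7–C11–C12–O12 is therefore a latent all-cis γ-butyrolactone, i.e. a butenolide once C7=C11 is unsaturated and C6 is raised to the acid level.
- Cuts: C9–C10 (alkenyl + aldehyde, leaves the 10-methylene), C5–C6 (allyl + aldehyde, leaves the 4-methylene), the lactone C6–O12, then C11–C12 of the butenolide.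
- Forward: enol triflate + 4-methylpent-3-enal gives the butenolide (C11–C12); conjugate reduction; ring opening with acetylation of O12; aldehyde; indium allylation onto the chiral-pool cyclopentene; seven-membered ring by Nozaki–Hiyama–Kishi closure; C9 adjusted; desilylation.
- Stereochemistry: C12 by ligand control in the key step; C11 and C7 relayed from C12 on the butenolide; C1 from (S)-4-silyloxycyclopentenone; C3 by Luche reduction; C5/C6 by chair allylation (anti to the C1 substituent, Felkin-matched); C9 by CBS reduction.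

Key step: step 10

Remark: the sense of induction by the chiral ligand in step 10 and by the oxazaborolidine in step 20 is taken from the accepted models and is an assumption for these substrates.

**Step 1**
Reactants: 1 (S)-4-[(tert-butyldimethylsilyl)oxy]cyclopent-2-en-1-one; 2 (1-bromovinyl)trimethylsilane
Product: 5 (S)-4-[1-(trimethylsilyl)vinyl]cyclopent-2-en-1-one, via vinyl Grignard reagent 3 (not isolated), via trans silyloxy ketone 4 (not isolated)
Conditions: 2, Mg, THF, 40 °C; then 1, CuI·2LiCl (10 mol %), THF, −40 °C; aq NH4Cl; then DBU, CH2Cl2, 0 °C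
Reagents that add atoms: none
Why: Copper-catalysed conjugate addition of the α-silylvinyl Grignard reagent should occur trans to the 4-silyloxy group, and E1cB loss of silanol from 4 then leaves that centre as C1 of the 4-substituted cyclopentenone.

**Step 2**
Reactants: 5 (S)-4-[1-(trimethylsilyl)vinyl]cyclopent-2-en-1-one
Product: 6 (S)-4-(1-iodovinyl)cyclopent-2-en-1-one
Conditions: NIS, MeCN/ClCH2CN (4:1), 0 → 20 °C
Reagents that add atoms: N-iodosuccinimide O=C1CCC(=O)N1I
Why: Ipso-iododesilylation of the vinylsilane gives the 2-iodoalkene needed for the later ring closure; the electron-poor enone double bond should not react.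

**Step 3**
Reactants: 6 (S)-4-(1-iodovinyl)cyclopent-2-en-1-one
Product: 7 (S)-2-(hydroxymethyl)-4-(1-iodovinyl)cyclopent-2-en-1-one
Conditions: 37 % aq HCHO, imidazole, THF/H2O (1:1), 20 °C
Reagents that add atoms: formaldehyde C=O
Why: Morita–Baylis–Hillman reaction under nucleophilic catalysis places the future 4-methylene carbon on the enone α-carbon.

**Step 4**
Reactants: 7 (S)-2-(hydroxymethyl)-4-(1-iodovinyl)cyclopent-2-en-1-one
Product: 8 (1R,4S)-2-(hydroxymethyl)-4-(1-iodovinyl)cyclopent-2-en-1-ol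
Conditions: NaBH4, CeCl3·7H2O, MeOH, −78 °C
Reagents that add atoms: none
Why: Luche 1,2-reduction; hydride should add anti to the ring substituent and give the 1,4-cis alcohol (C3 of the target, R).

**Step 5**
Reactants: 8 (1R,4S)-2-(hydroxymethyl)-4-(1-iodovinyl)cyclopent-2-en-1-ol
Product: 9 (1R,4S)-2-(bromomethyl)-4-(1-iodovinyl)cyclopent-2-en-1-ol
Conditions: CBr4 (1.05 equiv), PPh3 (1.1 equiv), CH2Cl2, −30 °C
Reagents that add atoms: carbon tetrabromide BrC(Br)(Br)Br
Why: Appel bromination should be faster at the unhindered primary allylic hydroxyl than at the secondary one.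

**Step 6**
Reactants: 9 (1R,4S)-2-(bromomethyl)-4-(1-iodovinyl)cyclopent-2-en-1-ol
Product: 10 {[(1R,4S)-2-(bromomethyl)-4-(1-iodovinyl)cyclopent-2-en-1-yl]oxy}(tert-butyl)dimethylsilane
Conditions: TBSOTf, 2,6-lutidine, CH2Cl2, −78 °C
Reagents that add atoms: tert-butyldimethylsilyl triflate CC(C)(C)[Si](C)(C)OS(=O)(=O)C(F)(F)F
Why: Silylation with the silyl triflate and a non-nucleophilic base protects the secondary alcohol without displacing the allylic bromide.

**Step 7**
Reactants: 11 4-methylpent-3-en-1-ol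
Product: 12 4-methylpent-3-enal
Conditions: Dess–Martin periodinane, NaHCO3, CH2Cl2, 0 °C; used cold without purification
Reagents that add atoms: none
Why: Buffered Dess–Martin oxidation is non-basic and should not move the β,γ-double bond into conjugation.

**Step 8**
Reactants: 13 ethyl acetoacetate; 14 (2-bromoethoxy)(tert-butyl)dimethylsilane
Product: 15 ethyl 2-acetyl-4-[(tert-butyldimethylsilyl)oxy]butanoate (racemic)
Conditions: NaH, NaI (10 mol %), THF/DMF, 0 → 60 °C
Reagents that add atoms: none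
Why: C-alkylation of the acetoacetate sodium enolate with iodide catalysis installs C8–C9; the stereocentre is removed in the next step.

**Step 9**
Reactants: 15 ethyl 2-acetyl-4-[(tert-butyldimethylsilyl)oxy]butanoate
Product: 16 ethyl (Z)-2-{2-[(tert-butyldimethylsilyl)oxy]ethyl}-3-[(trifluoromethanesulfonyl)oxy]but-2-enoate
Conditions: NaH, Et2O, 0 °C; Tf2O, −20 °C
Reagents that add atoms: triflic anhydride O=S(=O)(OS(=O)(=O)C(F)(F)F)C(F)(F)F
Why: O-triflation of the chelated U-shaped sodium enolate should give the Z enol triflate, with triflate and ester cis as lactonisation requires.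

**Step 10**
Reactants: 16 ethyl (Z)-2-{2-[(tert-butyldimethylsilyl)oxy]ethyl}-3-[(trifluoromethanesulfonyl)oxy]but-2-enoate; 12 4-methylpent-3-enal
Product: 18 (S)-3-{2-[(tert-butyldimethylsilyl)oxy]ethyl}-4-methyl-5-(3-methylbut-2-en-1-yl)furan-2(5H)-one, via Z hydroxy ester 17 (not isolated)
Conditions: CrCl2 (4 equiv), NiCl2 (2 mol %), chiral 2-(2-sulfonamidoaryl)oxazoline ligand (enantiomer for Re-face delivery), Et3N, THF, 20 °C; aq work-up; PPTS (cat.), CH2Cl2
Reagents that add atoms: none
Why: Nickel(0) inserts into the C11–OTf bond with retention of the Z geometry and hands the alkenyl group to chromium(III); the alkenylchromium, bound to the chiral ligand, adds to the aldehyde carbon (C11–C12), and the chromium alkoxide, held cis to the ester on C7=C11, closes the furanone by attack on the ester carbonyl (5-exo-trig acyl substitution, O12–C6, loss of ethoxide). The closest known type is the Nozaki–Hiyama–Kishi coupling of β-triflyloxy or β-iodo enoates with aldehydes to give butenolides, in its ligand-controlled asymmetric variant. The only new stereocentre, C12, is set by the ligand on chromium (reagent control, Re-face attack, S). The step needs clean 1,2-addition to an enolisable β,γ-unsaturated aldehyde without isomerisation to the conjugated enal; the non-basic, carbonyl-selective organochromium secures this, and the Z geometry from step 9 secures ring closure. The ring made here is a helper: it should later fix C11 and C7, keep C6 at the acid level for chain extension, and mark O12 as the one oxygen that is acetylated.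

**Step 11**
Reactants: 18 (S)-3-{2-[(tert-butyldimethylsilyl)oxy]ethyl}-4-methyl-5-(3-methylbut-2-en-1-yl)furan-2(5H)-one
Product: 19 (3R,4S,5S)-3-{2-[(tert-butyldimethylsilyl)oxy]ethyl}-4-methyl-5-(3-methylbut-2-en-1-yl)dihydrofuran-2(3H)-one (all-cis)
Conditions: (IPr)CuCl (5 mol %), NaOt-Bu (5 mol %), (EtO)2MeSiH (2 equiv), t-BuOH (2 equiv), toluene, 20 °C
Reagents that add atoms: none
Why: Copper hydride conjugate reduction should deliver hydride to C11 anti to the C12 substituent, and t-BuOH should protonate the copper enolate at C7 from the same open face, so the three substituents end all-cis; the isolated trisubstituted alkene is not a substrate.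

**Step 12**
Reactants: 19 (3R,4S,5S)-3-{2-[(tert-butyldimethylsilyl)oxy]ethyl}-4-methyl-5-(3-methylbut-2-en-1-yl)dihydrofuran-2(3H)-one
Product: 21 (2R,3S,4S)-4-acetoxy-2-{2-[(tert-butyldimethylsilyl)oxy]ethyl}-N-methoxy-N,3,7-trimethyloct-6-enamide, via hydroxy Weinreb amide 20 (not isolated)
Conditions: MeNH(OMe)·HCl, i-PrMgCl, THF, −20 → 0 °C; then Ac2O, DMAP (cat.), 0 → 20 °C
Reagents that add atoms: N,O-dimethylhydroxylamine hydrochloride CNOC.Cl; acetic anhydride CC(=O)OC(C)=O
Why: Aminolysis by the magnesium amide opens the lactone and frees only O12, whose alkoxide is acetylated in the same flask before it can re-lactonise; this places the acetate on one oxygen out of four.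

**Step 13**
Reactants: 21 (2R,3S,4S)-4-acetoxy-2-{2-[(tert-butyldimethylsilyl)oxy]ethyl}-N-methoxy-N,3,7-trimethyloct-6-enamide
Product: 22 (2R,3S,4S)-4-acetoxy-2-{2-[(tert-butyldimethylsilyl)oxy]ethyl}-3,7-dimethyloct-6-enal
Conditions: Cp2Zr(H)Cl (1.5 equiv), THF, 20 °C, 20 min; used at once
Reagents that add atoms: none
Why: Schwartz reagent reduces the tertiary (Weinreb) amide to the aldehyde through a stable zirconium hemiaminal and should leave the acetate and the trisubstituted alkene alone.

**Step 14**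
Reactants: 10 {[(1R,4S)-2-(bromomethyl)-4-(1-iodovinyl)cyclopent-2-en-1-yl]oxy}(tert-butyl)dimethylsilane; 22 (2R,3S,4S)-4-acetoxy-2-{2-[(tert-butyldimethylsilyl)oxy]ethyl}-3,7-dimethyloct-6-enal
Product: 23 9,10-seco homoallylic alcohol (C5–C6 bond formed; 6-OH; 4-methylene; 1-(1-iodovinyl); 3-OTBS; 9-OTBS; 12-OAc; C1/C3/C5/C6/C7/C11/C12 as in the target)
Conditions: In powder, THF/H2O (3:1), 20 °C
Reagents that add atoms: none
Why: Barbier-type indium allylation through a Zimmerman–Traxler chair: the allylindium should react at C5 on the face anti to the C1 substituent, the cyclic E-type allyl unit should give the 5,6-anti product, and this sense coincides with Felkin–Anh addition to the α-branched aldehyde (matched pair), setting C5 and C6 and creating the 4-methylene group.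

**Step 15**
Reactants: 23 9,10-seco homoallylic alcohol
Product: 24 9,10-seco tris(silyl ether) (23 with 6-OTBS)
Conditions: TBSOTf, 2,6-lutidine, CH2Cl2, −78 → 0 °C
Reagents that add atoms: tert-butyldimethylsilyl triflate CC(C)(C)[Si](C)(C)OS(=O)(=O)C(F)(F)F
Why: Silyl triflate silylation of the hindered C6 hydroxyl prevents lactol formation with the C9 aldehyde to come.

**Step 16**
Reactants: 24 9,10-seco tris(silyl ether)
Product: 25 9,10-seco primary alcohol (free 9-OH; 3,6-bis-OTBS)
Conditions: HF·pyridine, pyridine, THF, 0 °C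
Reagents that add atoms: none
Why: Buffered HF·pyridine should cleave the primary silyl ether well before the two secondary ones.

**Step 17**
Reactants: 25 9,10-seco primary alcohol
Product: 26 9,10-seco aldehyde (C9 aldehyde; 1-(1-iodovinyl))
Conditions: Dess–Martin periodinane, NaHCO3, CH2Cl2, 0 → 20 °C
Reagents that add atoms: none
Why: Dess–Martin oxidation of the only free hydroxyl gives the aldehyde under conditions that spare the acetate, silyl ethers and alkenyl iodide.

**Step 18**
Reactants: 26 9,10-seco aldehyde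
Product: 27 hydroazulene allylic alcohol (9-OH as epimers; 10-methylene; 3,6-bis-OTBS; 12-OAc)
Conditions: CrCl2 (6 equiv), NiCl2 (1 mol %), DMSO/THF, 0.005 M, 20 °C
Reagents that add atoms: none
Why: Intramolecular Nozaki–Hiyama–Kishi reaction: the alkenylchromium from the 2-iodoalkene adds to the C9 aldehyde (7-exo-trig) and closes the seven-membered ring with the 10-methylene group in place; the C9 configuration is not relied on.

**Step 19**
Reactants: 27 hydroazulene allylic alcohol
Product: 28 hydroazulene enone (9-ketone; 10-methylene; 3,6-bis-OTBS; 12-OAc)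
Conditions: Dess–Martin periodinane, NaHCO3, CH2Cl2, 20 °C
Reagents that add atoms: none
Why: Oxidation of the only free hydroxyl merges both C9 epimers into one α-methylene ketone.

**Step 20**
Reactants: 28 hydroazulene enone
Product: 29 (9S)-alcohol (3,6-bis-O-TBS ether of the target)
Conditions: (R)-2-methyl-CBS-oxazaborolidine (0.5 equiv), catecholborane, toluene, −78 °C
Reagents that add atoms: none
Why: Corey–Bakshi–Shibata reduction; with the α-methylene branch as the large group the (R)-catalyst should give 9S, and catecholborane at −78 °C should avoid hydroboration and 1,4-reduction.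

**Step 21**
Reactants: 29 (9S)-alcohol
Product: 30 (2S,3S)-6-methyl-2-[(2R,3aR,4S,5R,7S,8aS)-2,4,7-trihydroxy-3,8-dimethylidenedecahydroazulen-5-yl]hept-5-en-3-yl acetate
Conditions: HF·pyridine (excess), pyridine, THF, 0 → 20 °C
Reagents that add atoms: none
Why: Buffered fluoride cleavage of the two secondary silyl ethers should neither hydrolyse nor shift the acetate.

**Compound list**

1 | (S)-4-[(tert-butyldimethylsilyl)oxy]cyclopent-2-en-1-one | O=C1C=C[C@@H](O[Si](C)(C)C(C)(C)C)C1 | starting material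
2 | (1-bromovinyl)trimethylsilane | C=C(Br)[Si](C)(C)C | starting material
3 | [1-(trimethylsilyl)vinyl]magnesium bromide | C=C([Mg]Br)[Si](C)(C)C | intermediate
4 | (3S,4S)-4-[(tert-butyldimethylsilyl)oxy]-3-[1-(trimethylsilyl)vinyl]cyclopentan-1-one (3,4-trans) | O=C1C[C@H](C(=C)[Si](C)(C)C)[C@@H](O[Si](C)(C)C(C)(C)C)C1 | intermediate
5 | (S)-4-[1-(trimethylsilyl)vinyl]cyclopent-2-en-1-one | O=C1C=C[C@@H](C(=C)[Si](C)(C)C)C1 | intermediate
6 | (S)-4-(1-iodovinyl)cyclopent-2-en-1-one | O=C1C=C[C@@H](C(I)=C)C1 | intermediate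
7 | (S)-2-(hydroxymethyl)-4-(1-iodovinyl)cyclopent-2-en-1-one | O=C1C(CO)=C[C@@H](C(I)=C)C1 | intermediate
8 | (1R,4S)-2-(hydroxymethyl)-4-(1-iodovinyl)cyclopent-2-en-1-ol | O[C@H]1C(CO)=C[C@@H](C(I)=C)C1 | intermediate
9 | (1R,4S)-2-(bromomethyl)-4-(1-iodovinyl)cyclopent-2-en-1-ol | O[C@H]1C(CBr)=C[C@@H](C(I)=C)C1 | intermediate
10 | {[(1R,4S)-2-(bromomethyl)-4-(1-iodovinyl)cyclopent-2-en-1-yl]oxy}(tert-butyl)dimethylsilane | CC(C)(C)[Si](C)(C)O[C@H]1C(CBr)=C[C@@H](C(I)=C)C1 | intermediate
11 | 4-methylpent-3-en-1-ol | CC(C)=CCCO | starting material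
12 | 4-methylpent-3-enal | CC(C)=CCC=O | intermediate
13 | ethyl acetoacetate | CCOC(=O)CC(C)=O | starting material
14 | (2-bromoethoxy)(tert-butyl)dimethylsilane | BrCCO[Si](C)(C)C(C)(C)C | starting material
15 | ethyl 2-acetyl-4-[(tert-butyldimethylsilyl)oxy]butanoate (racemic) | CCOC(=O)C(CCO[Si](C)(C)C(C)(C)C)C(C)=O | intermediate
16 | ethyl (Z)-2-{2-[(tert-butyldimethylsilyl)oxy]ethyl}-3-[(trifluoromethanesulfonyl)oxy]but-2-enoate | CCOC(=O)/C(CCO[Si](C)(C)C(C)(C)C)=C(/C)OS(=O)(=O)C(F)(F)F | intermediate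
17 | ethyl (2Z,4S)-2-{2-[(tert-butyldimethylsilyl)oxy]ethyl}-4-hydroxy-3,7-dimethylocta-2,6-dienoate | CCOC(=O)/C(CCO[Si](C)(C)C(C)(C)C)=C(/C)[C@@H](O)CC=C(C)C | intermediate
18 | (S)-3-{2-[(tert-butyldimethylsilyl)oxy]ethyl}-4-methyl-5-(3-methylbut-2-en-1-yl)furan-2(5H)-one | O=C1O[C@@H](CC=C(C)C)C(C)=C1CCO[Si](C)(C)C(C)(C)C | intermediate
19 | (3R,4S,5S)-3-{2-[(tert-butyldimethylsilyl)oxy]ethyl}-4-methyl-5-(3-methylbut-2-en-1-yl)dihydrofuran-2(3H)-one (all-cis) | O=C1O[C@@H](CC=C(C)C)[C@@H](C)[C@H]1CCO[Si](C)(C)C(C)(C)C | intermediate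
20 | (2R,3S,4S)-2-{2-[(tert-butyldimethylsilyl)oxy]ethyl}-4-hydroxy-N-methoxy-N,3,7-trimethyloct-6-enamide | CON(C)C(=O)[C@@H]([C@H](C)[C@H](CC=C(C)C)O)CCO[Si](C)(C)C(C)(C)C | intermediate
21 | (2R,3S,4S)-4-acetoxy-2-{2-[(tert-butyldimethylsilyl)oxy]ethyl}-N-methoxy-N,3,7-trimethyloct-6-enamide | CON(C)C(=O)[C@@H]([C@H](C)[C@H](CC=C(C)C)OC(C)=O)CCO[Si](C)(C)C(C)(C)C | intermediate
22 | (2R,3S,4S)-4-acetoxy-2-{2-[(tert-butyldimethylsilyl)oxy]ethyl}-3,7-dimethyloct-6-enal | O=C[C@@H]([C@H](C)[C@H](CC=C(C)C)OC(C)=O)CCO[Si](C)(C)C(C)(C)C | intermediate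
23 | 9,10-seco homoallylic alcohol (6-OH; 4-methylene; 1-(1-iodovinyl); 3-OTBS; 9-OTBS; 12-OAc; stereocentres as in the target) | C=C1[C@H]([C@@H](O)[C@@H]([C@H](C)[C@H](CC=C(C)C)OC(C)=O)CCO[Si](C)(C)C(C)(C)C)[C@@H](C(I)=C)C[C@H]1O[Si](C)(C)C(C)(C)C | intermediate
24 | 9,10-seco tris(silyl ether) (23 with 6-OTBS) | C=C1[C@H]([C@@H](O[Si](C)(C)C(C)(C)C)[C@@H]([C@H](C)[C@H](CC=C(C)C)OC(C)=O)CCO[Si](C)(C)C(C)(C)C)[C@@H](C(I)=C)C[C@H]1O[Si](C)(C)C(C)(C)C | intermediate
25 | 9,10-seco primary alcohol (free 9-OH; 3,6-bis-OTBS) | C=C1[C@H]([C@@H](O[Si](C)(C)C(C)(C)C)[C@@H]([C@H](C)[C@H](CC=C(C)C)OC(C)=O)CCO)[C@@H](C(I)=C)C[C@H]1O[Si](C)(C)C(C)(C)C | intermediate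
26 | 9,10-seco aldehyde (C9 aldehyde; 3,6-bis-OTBS) | C=C1[C@H]([C@@H](O[Si](C)(C)C(C)(C)C)[C@@H]([C@H](C)[C@H](CC=C(C)C)OC(C)=O)CC=O)[C@@H](C(I)=C)C[C@H]1O[Si](C)(C)C(C)(C)C | intermediate
27 | hydroazulene allylic alcohol (9-OH epimers; 3,6-bis-OTBS; 12-OAc) | C=C1[C@@H]2[C@@H](O[Si](C)(C)C(C)(C)C)[C@@H]([C@H](C)[C@H](CC=C(C)C)OC(C)=O)CC(O)C(=C)[C@H]2C[C@H]1O[Si](C)(C)C(C)(C)C | intermediate
28 | hydroazulene enone (9-ketone; 3,6-bis-OTBS; 12-OAc) | C=C1[C@@H]2[C@@H](O[Si](C)(C)C(C)(C)C)[C@@H]([C@H](C)[C@H](CC=C(C)C)OC(C)=O)CC(=O)C(=C)[C@H]2C[C@H]1O[Si](C)(C)C(C)(C)C | intermediate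
29 | (9S)-alcohol (3,6-bis-O-TBS ether of the target) | C=C1[C@@H]2[C@@H](O[Si](C)(C)C(C)(C)C)[C@@H]([C@H](C)[C@H](CC=C(C)C)OC(C)=O)C[C@H](O)C(=C)[C@H]2C[C@H]1O[Si](C)(C)C(C)(C)C | intermediate
30 | (2S,3S)-6-methyl-2-[(2R,3aR,4S,5R,7S,8aS)-2,4,7-trihydroxy-3,8-dimethylidenedecahydroazulen-5-yl]hept-5-en-3-yl acetate | C=C1[C@@H]2[C@@H](O)[C@@H]([C@H](C)[C@H](CC=C(C)C)OC(C)=O)C[C@H](O)C(=C)[C@H]2C[C@H]1O | target

**Step count and risks**

Total step count: 21. Longest linear sequence: 14 steps (steps 8–21 from 13/14, or steps 1–6 and 14–21 from 1).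

Steps most likely to fail:

Step 11. Hydride transfer to the tetrasubstituted β-carbon may be slow, and facial control in the protonation at C7 may be lost (the all-cis lactone is the less stable epimer). Fallback, from 16 back to 19: the lactone is made by catalytic syn-hydrogenation on a side chain that carries no other alkene. Triflate 16 is coupled under the step-10 conditions with commercial 3-(benzyloxy)propanal; this should give, through ethyl (2Z,4S)-6-(benzyloxy)-2-{2-[(tert-butyldimethylsilyl)oxy]ethyl}-4-hydroxy-3-methylhex-2-enoate F1, the benzyloxyethyl butenolide F2. Hydrogenation over Pd/C (H2, 40 bar, EtOAc) should add both hydrogens anti to the C12 substituent and cleave the benzyl ether in the same operation, giving the all-cis hydroxyethyl lactone F3. Dess–Martin oxidation gives the lactone aldehyde F4, and a salt-free Wittig reaction with isopropylidenetriphenylphosphorane at −78 °C builds the C14=C15 alkene and returns to 19.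

Step 14. The α-branched aldehyde 22 may epimerise at C7 before it is captured, and facial selectivity in the C5–C6 bond formation may be incomplete. Fallback, from 19 back to 23: the free aldehyde is avoided. Lactone 19 is reduced with DIBAL-H (−78 °C) to the lactol F5, which is allylated with 10 and indium in THF/H2O; lactols react through the small equilibrium amount of hydroxy aldehyde, which is trapped as it forms. This should give the 6,12-diol F6. Selective acetylation of the less hindered side-chain hydroxyl at C12 (Ac2O, 2,4,6-collidine, −20 °C) rejoins the route at 23.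

Step 18. Oligomerisation and reduction of the C–I bond may compete with the seven-membered ring closure. Fallback, from 26 back to 28: the ring is closed at the ketone oxidation level. Aldehyde 26 is oxidised (NaClO2, NaH2PO4, 2-methylbut-2-ene) to the seco acid F7 and converted (2,2′-dipyridyl disulfide, PPh3) into the S-2-pyridyl thioester F8. Nickel/zirconium-mediated alkenyl iodide–thioester ketone coupling (NiBr2·dtbbpy cat., Cp2ZrCl2, Zn, DMI, high dilution) should give enone 28 directly, which also removes step 19.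

**Further compounds**

F1 | step 11 | ethyl (2Z,4S)-6-(benzyloxy)-2-{2-[(tert-butyldimethylsilyl)oxy]ethyl}-4-hydroxy-3-methylhex-2-enoate | CCOC(=O)/C(CCO[Si](C)(C)C(C)(C)C)=C(/C)[C@@H](O)CCOCc1ccccc1
F2 | step 11 | (S)-5-[2-(benzyloxy)ethyl]-3-{2-[(tert-butyldimethylsilyl)oxy]ethyl}-4-methylfuran-2(5H)-one | O=C1O[C@@H](CCOCc2ccccc2)C(C)=C1CCO[Si](C)(C)C(C)(C)C
F3 | step 11 | all-cis 3-{2-[(tert-butyldimethylsilyl)oxy]ethyl}-5-(2-hydroxyethyl)-4-methyldihydrofuran-2(3H)-one | O=C1O[C@@H](CCO)[C@@H](C)[C@H]1CCO[Si](C)(C)C(C)(C)C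
F4 | step 11 | all-cis 2-(4-{2-[(tert-butyldimethylsilyl)oxy]ethyl}-3-methyl-5-oxotetrahydrofuran-2-yl)acetaldehyde | O=C1O[C@@H](CC=O)[C@@H](C)[C@H]1CCO[Si](C)(C)C(C)(C)C
F5 | step 14 | all-cis 3-{2-[(tert-butyldimethylsilyl)oxy]ethyl}-4-methyl-5-(3-methylbut-2-en-1-yl)tetrahydrofuran-2-ol (anomers) | OC1O[C@@H](CC=C(C)C)[C@@H](C)[C@H]1CCO[Si](C)(C)C(C)(C)C
F6 | step 14 | 9,10-seco 6,12-diol (23 without the acetyl group) | C=C1[C@H]([C@@H](O)[C@@H]([C@H](C)[C@H](CC=C(C)C)O)CCO[Si](C)(C)C(C)(C)C)[C@@H](C(I)=C)C[C@H]1O[Si](C)(C)C(C)(C)C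
F7 | step 18 | 9,10-seco carboxylic acid (26 oxidised at C9) | C=C1[C@H]([C@@H](O[Si](C)(C)C(C)(C)C)[C@@H]([C@H](C)[C@H](CC=C(C)C)OC(C)=O)CC(=O)O)[C@@H](C(I)=C)C[C@H]1O[Si](C)(C)C(C)(C)C
F8 | step 18 | 9,10-seco S-(pyridin-2-yl) thioester | C=C1[C@H]([C@@H](O[Si](C)(C)C(C)(C)C)[C@@H]([C@H](C)[C@H](CC=C(C)C)OC(C)=O)CC(=O)Sc2ccccn2)[C@@H](C(I)=C)C[C@H]1O[Si](C)(C)C(C)(C)C
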